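The readings are calculated with constants of no real substance.

The question is which flask, alpha or delta, ends with more product; here each is held against the amount its reagent allows in the time it has.

in all of them: free catalyst 15 mol%
- oak: starting material 0.050 M; reagent 0.39 equiv; temperature −65 °C; run made earlier
- larch: starting material 0.050 M; reagent 0.67 equiv; temperature −40 °C; run made earlier
- birch: starting material 0.090 M; reagent 0.50 equiv; temperature −65 °C; run made earlier
- alpha: starting material 0.20 M; reagent 1.00 equiv; at −60 °C throughout; time 5.0 d
- delta: starting material 0.050 M; reagent 0.500 equiv; at −20 °C until 40 h, from then on at −60 °C; time 5.0 d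

- oak (time / d: product / %): 3.00: 0; 10.0: 0; 15.0: 0; 25.0: 0; 40.0: 1; 50.0: 1
- larch (time / d: product / %): 0.833: 0; 3.00: 2; 5.00: 8; 6.00: 7; 10.0: 14; 15.0: 25
- birch (time / d: product / %): 4.00: 0; 8.00: 1; 12.0: 0; 25.0: 1; 50.0: 1

(each reading ± 2 percentage points)

- the flask that ends with the higher amount of product, in percent of the starting material charged, or "neither" when 2 percentage points or less lies between them (alpha / delta / neither)
- final product, as a percentage of the starting material charged, in alpha
- final product, as a percentage of the starting material charged, in delta

- steps that have been proposed: starting material + free catalyst -> catalyst intermediate A; reagent + catalyst intermediate A -> catalyst intermediate B; catalyst intermediate B <-> free catalyst + product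
- where the amount of starting material changes, what is given in equivalents or mol% on it follows

Delta holds less reagent than starting material, so reagent is its limiting reagent. On the proposed steps, each product passes through one reagent, so product, catalyst intermediate B and unreacted reagent together account for the reagent charged. Delta therefore has 50.0% as its reagent ceiling, the charged equivalents of reagent read as per cent of the starting material.

The rates form a ladder. At the top stands the pace that would reach this ceiling within delta's warm hold of 40 h. Next comes larch, which made 25% in 15.0 d, a pace needing 30.0 d for delta's ceiling. So delta's warm stage must run 18.0 times larch's pace to reach it. Lowest stands oak, whose 1% in 50.0 d lies within the scatter and needs 2500 d for the same ceiling. Read at oak's pace, delta's cold remainder adds 0.0667%, less than the scatter of 2 percentage points, so delta should keep what its warm hold made. Alpha stays cold throughout under a ceiling of 100%, and oak's pace, unscaled, gives it 0.100% in this reckoning.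

The forecast says delta, with 2% (0.5% to 6%) for alpha, which is higher than this reckoning, and 34% (18% to 50%) for delta. It takes the warm stage as 15 to 20 times larch's pace, with delta “capped at 50 % by 0.5 equiv reagent”.

Delta ends at 31.6% and alpha at 0.0770%, so delta holds more product than alpha. Delta already held 31.5% product at the change of temperature, after 1.67 d. At the end, 32% of delta's reagent remains, so 34.0% of the starting material charged is used out of the ceiling of 50.0%: the product, plus catalyst intermediate B at 2.57% of the starting material.

    starting material + free catalyst → catalyst intermediate A (k = 0.0290 /M/s, Ea = 49.0 kJ/mol)
    reagent + catalyst intermediate A → catalyst intermediate B (k = 0.00140 /M/s, Ea = 62.0 kJ/mol)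
    catalyst intermediate B ⇌ free catalyst + product (K = 0.0250 M, k = 6.60 × 10⁻⁵ /s, Ea = 78.0 kJ/mol, ΔH = −79.0 kJ/mol)
    (constants at −20 °C)

The same flask as delta with 0.300 equiv of reagent has a ceiling of 30.0%. The computed flask gives 20.2%, with 28% of its reagent left.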